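**Retrosynthetic overview**
- The aryl tiglate is put on last, by a one-pot exchange of a phenol TIPS ether for the tigloyl group.
- Key disconnection: the bond between the quaternary oxirane carbon and the CH2O(isovaleryl) carbon. The benzylic oxirane carbon is used as a carbanion (a configurationally stable α-lithiated (R)-aryloxirane) and adds to formaldehyde with retention; the alkoxide is acylated in the same flask.
- The (R)-aryloxirane comes from an α-chloro ketone by asymmetric transfer hydrogenation and ring closure.
- The α-chloro ketone comes from 2,5-dimethoxytoluene and chloroacetyl chloride (Friedel–Crafts acylation with ortho-demethylation), then O-silylation.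
- Rings: the arene is bought; the oxirane is the only ring formed (step 3) and is kept intact to the end.

Assumption: read from the SMILES, the target is the (R)-epoxide and the (E)-enoate (tiglate); monomeric formaldehyde is taken as made by cracking commercial paraformaldehyde.

**Step 1**
Reactants: 1 2,5-dimethoxytoluene; 2 chloroacetyl chloride
Product: 4 2-chloro-1-(2-hydroxy-5-methoxy-4-methylphenyl)ethan-1-one, via dimethoxy chloroketone 3 (not isolated)
Conditions: AlCl3 (2.5 equiv), CH2Cl2, 0 °C → reflux; ice/aq HCl
Reagents that add atoms: none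
Why: Friedel–Crafts acylation goes para to the methyl group and ortho to a methoxy group; AlCl3 then cleaves only the methoxy group ortho to the new ketone through a six-membered aluminium chelate, as known for 1,4-dimethoxyarenes.

**Step 2**
Reactants: 4 2-chloro-1-(2-hydroxy-5-methoxy-4-methylphenyl)ethan-1-one
Product: 5 2-chloro-1-[5-methoxy-4-methyl-2-(triisopropylsilyloxy)phenyl]ethan-1-one
Conditions: TIPSOTf (1.1 equiv), 2,6-lutidine (1.5 equiv), CH2Cl2, −78 → 0 °C
Reagents that add atoms: triisopropylsilyl trifluoromethanesulfonate (TIPSOTf), CC(C)[Si](C(C)C)(C(C)C)OS(=O)(=O)C(F)(F)F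
Why: O-silylation of the hydrogen-bonded phenol with a silyl triflate and a hindered weak base, which is fast at low temperature and does not make the phenoxide that would close onto the CH2Cl carbon (coumaranone formation).

**Step 3**
Reactants: 5 2-chloro-1-[5-methoxy-4-methyl-2-(triisopropylsilyloxy)phenyl]ethan-1-one
Product: 7 (R)-2-[5-methoxy-4-methyl-2-(triisopropylsilyloxy)phenyl]oxirane, via (R)-chlorohydrin 6 (not isolated)
Conditions: Cp*RhCl[(S,S)-TsDPEN] (0.5 mol %), HCO2H/Et3N (5:2), EtOAc, 25 °C; then 4 M aq NaOH (to pH > 12), iPrOH, 0 °C, 1 h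
Reagents that add atoms: none
Why: Noyori–Ikariya asymmetric transfer hydrogenation of the α-chloro ketone sets the benzylic stereocentre; the (S,S)-ligand should give the (R)-chlorohydrin (same facial sense as (S)-1-arylethanols, the descriptor changes because CH2Cl outranks aryl), and hydroxide then closes the oxirane by intramolecular Williamson displacement at CH2Cl, which does not touch that centre.

**Step 4**
Reactants: 7 (R)-2-[5-methoxy-4-methyl-2-(triisopropylsilyloxy)phenyl]oxirane; 8 formaldehyde (monomer, from cracked paraformaldehyde, as a THF solution); 9 3-methylbutanoic (isovaleric) anhydride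
Product: 12 [(2R)-2-[5-methoxy-4-methyl-2-(triisopropylsilyloxy)phenyl]oxiran-2-yl]methyl 3-methylbutanoate, via oxiranyllithium 10 (not isolated), via lithium alkoxide 11 (not isolated)
Conditions: s-BuLi (1.2 equiv), TMEDA (3 equiv), THF, −98 °C, 20 min; CH2O (1.3 equiv), −98 → −78 °C; then 9 (3 equiv), −78 → −20 °C; aq NaHCO3
Reagents that add atoms: none
Why: α-Lithiation and electrophilic trapping of an aryloxirane (oxiranyl anion chemistry): the benzylic oxirane C–H is removed by s-BuLi/TMEDA to give a lithiated oxirane that keeps its configuration at −98 °C and adds to formaldehyde with retention, so the quaternary stereocentre is set directly from 7; the lithium alkoxide is then O-acylated by the anhydride before it can undergo the degenerate Payne rearrangement. The bulky TIPS ether resists s-BuLi and does not direct ortho-lithiation.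

**Step 5**
Reactants: 12 [(2R)-2-[5-methoxy-4-methyl-2-(triisopropylsilyloxy)phenyl]oxiran-2-yl]methyl 3-methylbutanoate; 13 (2E)-2-methylbut-2-enoic (tiglic) anhydride
Product: 15 2-[(2R)-2-[(3-methylbutanoyloxy)methyl]oxiran-2-yl]-4-methoxy-5-methylphenyl (2E)-2-methylbut-2-enoate, via caesium phenoxide 14 (not isolated)
Conditions: CsF (2 equiv), 13 (2.5 equiv), dry DMF, 0 °C → rt; pH 7 phosphate buffer work-up
Reagents that add atoms: none
Why: One-pot desilylative acylation: fluoride cleaves the aryl O–Si bond and the phenoxide is acylated at once by the anhydride already present, so the free o-hydroxyaryl epoxide (prone to quinone-methide-type ring opening) does not build up; the epoxide, the alkyl ester and the (E)-geometry are not affected by these neutral to weakly basic conditions.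

**Compound list**
1 | 2,5-dimethoxytoluene (1,4-dimethoxy-2-methylbenzene) | Cc1cc(OC)ccc1OC | starting material
2 | chloroacetyl chloride | ClCC(=O)Cl | starting material
3 | 2-chloro-1-(2,5-dimethoxy-4-methylphenyl)ethan-1-one | O=C(CCl)c1cc(OC)c(C)cc1OC | intermediate
4 | 2-chloro-1-(2-hydroxy-5-methoxy-4-methylphenyl)ethan-1-one | O=C(CCl)c1cc(OC)c(C)cc1O | intermediate
5 | 2-chloro-1-[5-methoxy-4-methyl-2-(triisopropylsilyloxy)phenyl]ethan-1-one | O=C(CCl)c1cc(OC)c(C)cc1O[Si](C(C)C)(C(C)C)C(C)C | intermediate
6 | (1R)-2-chloro-1-[5-methoxy-4-methyl-2-(triisopropylsilyloxy)phenyl]ethan-1-ol | COc1cc([C@@H](O)CCl)c(O[Si](C(C)C)(C(C)C)C(C)C)cc1C | intermediate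
7 | (R)-2-[5-methoxy-4-methyl-2-(triisopropylsilyloxy)phenyl]oxirane | COc1cc([C@@H]2CO2)c(O[Si](C(C)C)(C(C)C)C(C)C)cc1C | intermediate
8 | formaldehyde | C=O | starting material
9 | 3-methylbutanoic anhydride | CC(C)CC(=O)OC(=O)CC(C)C | starting material
10 | [(2R)-2-[5-methoxy-4-methyl-2-(triisopropylsilyloxy)phenyl]oxiran-2-yl]lithium | COc1cc([C@]2([Li])CO2)c(O[Si](C(C)C)(C(C)C)C(C)C)cc1C | intermediate
11 | lithium [(2S)-2-[5-methoxy-4-methyl-2-(triisopropylsilyloxy)phenyl]oxiran-2-yl]methanolate (same geometry as 12; the descriptor changes by ranking only) | COc1cc([C@]2(C[O-])CO2)c(O[Si](C(C)C)(C(C)C)C(C)C)cc1C.[Li+] | intermediate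
12 | [(2R)-2-[5-methoxy-4-methyl-2-(triisopropylsilyloxy)phenyl]oxiran-2-yl]methyl 3-methylbutanoate | COc1cc([C@]2(COC(=O)CC(C)C)CO2)c(O[Si](C(C)C)(C(C)C)C(C)C)cc1C | intermediate
13 | (2E)-2-methylbut-2-enoic anhydride (tiglic anhydride) | C/C=C(\C)C(=O)OC(=O)/C(C)=C/C | starting material
14 | caesium 2-[(2R)-2-[(3-methylbutanoyloxy)methyl]oxiran-2-yl]-4-methoxy-5-methylphenolate | COc1cc([C@]2(COC(=O)CC(C)C)CO2)c([O-])cc1C.[Cs+] | intermediate
15 | 2-[(2R)-2-[(3-methylbutanoyloxy)methyl]oxiran-2-yl]-4-methoxy-5-methylphenyl (2E)-2-methylbut-2-enoate | C/C=C(\C)C(=O)Oc1cc(C)c(OC)cc1[C@]1(COC(=O)CC(C)C)CO1 | target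

**Totals**
Total step count: 5. Longest linear sequence: 5 steps (1 → 4 → 5 → 7 → 12 → 15).

**Steps most likely to fail, with fallbacks**

Step 4 (most risky). Possible failures:
- competing ring lithiation at the C–H between the methoxy group and the oxirane;
- silyl shift from the phenol oxygen to the carbanion;
- decomposition of the electron-rich oxiranyllithium;
- acylated hemiformal by-products from excess formaldehyde.

Fallback: set out from 5 and come back at 12. The chloride of 5 is displaced with sodium 3-methylbutanoate (NaI cat., DMF, rt) to give the keto ester 2-[5-methoxy-4-methyl-2-(triisopropylsilyloxy)phenyl]-2-oxoethyl 3-methylbutanoate F1. F1 is then converted straight into 12 by a catalytic asymmetric Corey–Chaykovsky methylene transfer: dimethyloxosulfonium methylide (from Me3S(O)I and NaH), LaLi3(binaphthoxide)3 (5 mol %), tris(2,4,6-trimethoxyphenyl)phosphine oxide (5 mol %), 5 Å molecular sieves, THF, rt. Here the nucleophilic ylide carbon becomes the oxirane CH2 and the quaternary centre is set by the catalyst. I cannot state from memory which BINOL hand gives (R)-12; both are commercial, and the choice is made by HPLC comparison. Expect lower selectivity than for methyl ketones.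

Step 5. Possible failures: the phenoxide opens the benzylic epoxide before it is acylated, or the hindered aryl TIPS ether cleaves too slowly.

Fallback: set out from 12 and come back at 15 in two separate operations that never generate a naked phenoxide. Buffered desilylation (TBAF/AcOH 1:1, THF, 0 °C) gives the neutral phenol [(2R)-2-(2-hydroxy-5-methoxy-4-methylphenyl)oxiran-2-yl]methyl 3-methylbutanoate F2, isolated cold. F2 is then esterified with tiglic acid by carbodiimide activation (N,N'-diisopropylcarbodiimide, DMAP cat., CH2Cl2, 0 °C) to give 15.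

Step 3. Possible failures: the bulky ortho-silyloxy group slows the transfer hydrogenation or lowers its ee, or aqueous hydroxide attacks the aryl silyl ether during ring closure.

Fallback: set out from 5 and come back at 7 by resolution instead of asymmetric reduction. NaBH4 (MeOH, 0 °C) gives the racemic chlorohydrin rac-2-chloro-1-[5-methoxy-4-methyl-2-(triisopropylsilyloxy)phenyl]ethan-1-ol F3. K2CO3 in acetone closes it to the racemic oxirane rac-2-[5-methoxy-4-methyl-2-(triisopropylsilyloxy)phenyl]oxirane F4. Hydrolytic kinetic resolution of F4 with (R,R)-(salen)Co(OAc) (trivalent cobalt, 1 mol %) and H2O (0.55 equiv) in THF at rt hydrolyses the (S)-enantiomer to its diol and leaves (R)-7 (at most 50 %). The catalyst hand is my best recollection for simple terminal epoxides and should be confirmed on analytical scale.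

**Further compounds**
F1 | step 4 | 2-[5-methoxy-4-methyl-2-(triisopropylsilyloxy)phenyl]-2-oxoethyl 3-methylbutanoate | COc1cc(C(=O)COC(=O)CC(C)C)c(O[Si](C(C)C)(C(C)C)C(C)C)cc1C
F2 | step 5 | [(2R)-2-(2-hydroxy-5-methoxy-4-methylphenyl)oxiran-2-yl]methyl 3-methylbutanoate | COc1cc([C@]2(COC(=O)CC(C)C)CO2)c(O)cc1C
F3 | step 3 | rac-2-chloro-1-[5-methoxy-4-methyl-2-(triisopropylsilyloxy)phenyl]ethan-1-ol | COc1cc(C(O)CCl)c(O[Si](C(C)C)(C(C)C)C(C)C)cc1C
F4 | step 3 | rac-2-[5-methoxy-4-methyl-2-(triisopropylsilyloxy)phenyl]oxirane | COc1cc(C2CO2)c(O[Si](C(C)C)(C(C)C)C(C)C)cc1C
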